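**Retrosynthetic overview**
1. Target 22 ⇐ saponification/protodecarboxylation of ester 20; the C8 ester is a traceless blocking group that forces both ring-A C–C bonds to sit next to the OMe.
2. 20 ⇐ ionic hydrogenation of the C2 acetal in 19, which releases the chiral auxiliary.
3. 19 ⇐ 15 + 11 in one flask: an o-quinone methide [4+2] with a chiral E-enol ether closes ring C and sets C3, then heating the same flask converts the aryl propargyl ether into ring D.
4. 11 ⇐ alkynyl ether 9 (from 5) + aryl bromide 4 (from 1); 15 ⇐ prenylation/Mannich reaction of 12.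
5. Ring order: rings A and B are bought as benzenes; ring C forms first and ring D second, both in step 7.

Assumption: 1, 3, 5, 6, 12 and 13 are bought; alkoxide, phenoxide and acetylide salt forms count as forms of the numbered neutral compounds.

**Step 1**
Reactants: 1 3-hydroxyphenyl benzoate
Product: 2 4-bromo-3-hydroxyphenyl benzoate
Conditions: NBS (1.0 equiv), i-Pr2NH (10 mol %), CH2Cl2, −20 → 0 °C
Reagents that add atoms: N-bromosuccinimide, O=C1CCC(=O)N1Br
Why: Amine-mediated ortho-selective electrophilic bromination of a phenol puts Br on the less hindered carbon ortho to the free OH (para to the benzoate); no stereocenter.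

**Step 2**
Reactants: 2 4-bromo-3-hydroxyphenyl benzoate; 3 3-chloro-3-methylbut-1-yne
Product: 4 4-bromo-3-[(2-methylbut-3-yn-2-yl)oxy]phenyl benzoate
Conditions: DBU, CuCl2·2H2O (1 mol %), MeCN, 0 °C
Reagents that add atoms: none
Why: Copper-catalysed O-propargylation of a phenol with a tertiary propargylic chloride gives the aryl 1,1-dimethylpropargyl ether under conditions mild enough to keep the aryl benzoate.

**Step 3**
Reactants: 5 (1R,2S)-2-phenylcyclohexan-1-ol; 6 trichloroethylene
Product: 9 (1R,2S)-2-phenylcyclohexyl ethynyl ether, via dichlorovinyl ether 7 (not isolated), via chloroethynyl ether 8 (not isolated)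
Conditions: KH, THF, 0 °C; 6, −50 → 23 °C; n-BuLi (2.4 equiv), −78 → −40 °C; MeOH
Reagents that add atoms: none
Why: Alkoxide addition–elimination on trichloroethylene gives the E-dichlorovinyl ether, and n-BuLi then effects dehydrochlorination and Cl/Li exchange to the lithium alkoxyacetylide, which is protonated (alkynyl ether synthesis); the carbinol stereocenters are untouched.

**Step 4**
Reactants: 9 (1R,2S)-2-phenylcyclohexyl ethynyl ether; 4 4-bromo-3-[(2-methylbut-3-yn-2-yl)oxy]phenyl benzoate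
Product: 11 3-[(2-methylbut-3-yn-2-yl)oxy]-4-[(E)-2-{[(1R,2S)-2-phenylcyclohexyl]oxy}ethenyl]phenyl benzoate, via alkenylzirconocene 10 (not isolated)
Conditions: 9 (1.2 equiv), Cp2Zr(H)Cl (1.2 equiv), THF, 23 °C; then 4, Pd(P(t-Bu)3)2 (3 mol %), ZnCl2 (20 mol %), 40 °C
Reagents that add atoms: none
Why: Syn hydrozirconation puts Zr on the terminal carbon, and the E-alkenylzirconocene then undergoes stereoretentive Pd-catalysed Negishi-type cross-coupling with the aryl bromide, fixing the E enol ether geometry under base-free conditions that spare the benzoate and the terminal alkyne.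

**Step 5**
Reactants: 12 methyl 2,6-dihydroxy-4-methoxybenzoate; 13 1-bromo-3-methylbut-2-ene
Product: 14 methyl 2,6-dihydroxy-4-methoxy-3-(3-methylbut-2-en-1-yl)benzoate
Conditions: NaH (1.0 equiv), toluene, 0 → 23 °C; 13 (1.0 equiv)
Reagents that add atoms: none
Why: Ortho C-alkylation of the sodium phenoxide in a non-polar solvent (nuclear prenylation); the ester blocks the carbon between the two OH groups, so only the two equivalent positions flanking OMe can react.

**Step 6**
Reactants: 14 methyl 2,6-dihydroxy-4-methoxy-3-(3-methylbut-2-en-1-yl)benzoate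
Product: 15 methyl 3-[(dimethylamino)methyl]-2,6-dihydroxy-4-methoxy-5-(3-methylbut-2-en-1-yl)benzoate
Conditions: Me2NH (40 % aq.), CH2O (37 % aq.), EtOH, 23 → 50 °C
Reagents that add atoms: formaldehyde, C=O; dimethylamine, CNC
Why: Phenolic Mannich reaction at the only unsubstituted ring carbon, which is ortho to OH and OMe and para to OH.

**Step 7**
Reactants: 15 methyl 3-[(dimethylamino)methyl]-2,6-dihydroxy-4-methoxy-5-(3-methylbut-2-en-1-yl)benzoate; 11 3-[(2-methylbut-3-yn-2-yl)oxy]-4-[(E)-2-{[(1R,2S)-2-phenylcyclohexyl]oxy}ethenyl]phenyl benzoate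
Product: 19 methyl (2S,3R)-3-[5-(benzoyloxy)-2,2-dimethyl-2H-chromen-8-yl]-7-hydroxy-5-methoxy-6-(3-methylbut-2-en-1-yl)-2-{[(1R,2S)-2-phenylcyclohexyl]oxy}-3,4-dihydro-2H-chromene-8-carboxylate, via ammonium iodide 16 (not isolated), via ortho-quinone methide 17 (not isolated), via cycloadduct 18 (not isolated)
Conditions: 15 (1.4 equiv), MeI (1.4 equiv), DMF, 23 °C; then 11 (1.0 equiv), Et3N (1.6 equiv), 0 → 40 °C; then 130 °C
Reagents that add atoms: none
Why: Proposed new method: N-methylation turns the Mannich base into a benzylic trimethylammonium salt whose base-induced 1,4-elimination gives o-quinone methide 17, which adds to E-enol ether 11 in an inverse-electron-demand hetero-Diels–Alder reaction (closest known type: o-quinone methide cycloadditions with trans-2-phenylcyclohexyl enol ethers) suprafacially on the alkene face anti to the auxiliary phenyl of the s-trans conformer, closing ring C and setting C3 as R in (2S,3R)-18, after which heating triggers aryl propargyl ether Claisen rearrangement, 1,5-H shift and oxa-6π electrocyclisation at the only free ortho carbon to close ring D (closest known type: thermal 2,2-dimethylchromene synthesis) while the benzoate stops the neighbouring oxygen from competing; the minor (2R,3S) diastereomer is removed by chromatography.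

**Step 8**
Reactants: 19 methyl (2S,3R)-3-[5-(benzoyloxy)-2,2-dimethyl-2H-chromen-8-yl]-7-hydroxy-5-methoxy-6-(3-methylbut-2-en-1-yl)-2-{[(1R,2S)-2-phenylcyclohexyl]oxy}-3,4-dihydro-2H-chromene-8-carboxylate
Product: 20 methyl (3R)-3-[5-(benzoyloxy)-2,2-dimethyl-2H-chromen-8-yl]-7-hydroxy-5-methoxy-6-(3-methylbut-2-en-1-yl)-3,4-dihydro-2H-chromene-8-carboxylate
Conditions: Et3SiH (5 equiv), BF3·OEt2 (3 equiv), CH2Cl2, −78 → −40 °C; aq. NaHCO3
Reagents that add atoms: none
Why: Ionic hydrogenation of an acetal: BF3 ionises the more basic exocyclic alkoxy group to the chroman-2-yl oxocarbenium ion, which Et3SiH reduces at low temperature faster than C3 can deprotonate, so C3 stays R and the auxiliary is released for recovery.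

**Step 9**
Reactants: 20 methyl (3R)-3-[5-(benzoyloxy)-2,2-dimethyl-2H-chromen-8-yl]-7-hydroxy-5-methoxy-6-(3-methylbut-2-en-1-yl)-3,4-dihydro-2H-chromene-8-carboxylate
Product: 22 (3R)-3-(5-hydroxy-2,2-dimethyl-2H-chromen-8-yl)-5-methoxy-6-(3-methylbut-2-en-1-yl)-3,4-dihydro-2H-chromen-7-ol, via carboxylic acid 21 (not isolated)
Conditions: KOH (10 equiv), EtOH/H2O, 80 °C, Ar; then 2 M HCl to pH 3, 50 °C
Reagents that add atoms: none
Why: Saponification of the methyl ester and the aryl benzoate followed by acid-promoted protodecarboxylation of the 2,4,6-trioxygenated benzoic acid (ipso protonation) leaves C8–H; C3 is not acidic and is unaffected.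

**Compound list**
1 | 3-hydroxyphenyl benzoate | O=C(Oc1cccc(O)c1)c1ccccc1 | starting material
2 | 4-bromo-3-hydroxyphenyl benzoate | O=C(Oc1ccc(Br)c(O)c1)c1ccccc1 | intermediate
3 | 3-chloro-3-methylbut-1-yne | CC(C)(Cl)C#C | starting material
4 | 4-bromo-3-[(2-methylbut-3-yn-2-yl)oxy]phenyl benzoate | O=C(Oc1ccc(Br)c(OC(C)(C)C#C)c1)c1ccccc1 | intermediate
5 | (1R,2S)-2-phenylcyclohexan-1-ol | O[C@@H]1CCCC[C@H]1c1ccccc1 | starting material
6 | trichloroethylene | ClC=C(Cl)Cl | starting material
7 | (1R,2S)-2-phenylcyclohexyl (E)-1,2-dichloroethenyl ether | Cl/C=C(/Cl)O[C@@H]1CCCC[C@H]1c1ccccc1 | intermediate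
8 | (1R,2S)-2-phenylcyclohexyl chloroethynyl ether | ClC#CO[C@@H]1CCCC[C@H]1c1ccccc1 | intermediate
9 | (1R,2S)-2-phenylcyclohexyl ethynyl ether | C#CO[C@@H]1CCCC[C@H]1c1ccccc1 | intermediate
10 | chlorobis(cyclopentadienyl)[(E)-2-{[(1R,2S)-2-phenylcyclohexyl]oxy}ethenyl]zirconium | Cl[Zr](/C=C/O[C@@H]1CCCC[C@H]1c1ccccc1)(C1C=CC=C1)C1C=CC=C1 | intermediate
11 | 3-[(2-methylbut-3-yn-2-yl)oxy]-4-[(E)-2-{[(1R,2S)-2-phenylcyclohexyl]oxy}ethenyl]phenyl benzoate | O=C(Oc1ccc(/C=C/O[C@@H]2CCCC[C@H]2c2ccccc2)c(OC(C)(C)C#C)c1)c1ccccc1 | intermediate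
12 | methyl 2,6-dihydroxy-4-methoxybenzoate | COC(=O)c1c(O)cc(OC)cc1O | starting material
13 | 1-bromo-3-methylbut-2-ene | CC(C)=CCBr | starting material
14 | methyl 2,6-dihydroxy-4-methoxy-3-(3-methylbut-2-en-1-yl)benzoate | COC(=O)c1c(O)cc(OC)c(CC=C(C)C)c1O | intermediate
15 | methyl 3-[(dimethylamino)methyl]-2,6-dihydroxy-4-methoxy-5-(3-methylbut-2-en-1-yl)benzoate | COC(=O)c1c(O)c(CN(C)C)c(OC)c(CC=C(C)C)c1O | intermediate
16 | [2,4-dihydroxy-6-methoxy-3-(methoxycarbonyl)-5-(3-methylbut-2-en-1-yl)benzyl]trimethylammonium iodide | COC(=O)c1c(O)c(C[N+](C)(C)C)c(OC)c(CC=C(C)C)c1O.[I-] | intermediate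
17 | methyl 2-hydroxy-4-methoxy-5-methylidene-3-(3-methylbut-2-en-1-yl)-6-oxocyclohexa-1,3-diene-1-carboxylate | COC(=O)C1=C(O)C(CC=C(C)C)=C(OC)C(=C)C1=O | intermediate
18 | methyl (2S,3R)-3-{4-(benzoyloxy)-2-[(2-methylbut-3-yn-2-yl)oxy]phenyl}-7-hydroxy-5-methoxy-6-(3-methylbut-2-en-1-yl)-2-{[(1R,2S)-2-phenylcyclohexyl]oxy}-3,4-dihydro-2H-chromene-8-carboxylate | COC(=O)c1c(O)c(CC=C(C)C)c(OC)c2c1O[C@H](O[C@@H]3CCCC[C@H]3c3ccccc3)[C@@H](c3ccc(OC(=O)c4ccccc4)cc3OC(C)(C)C#C)C2 | intermediate
19 | methyl (2S,3R)-3-[5-(benzoyloxy)-2,2-dimethyl-2H-chromen-8-yl]-7-hydroxy-5-methoxy-6-(3-methylbut-2-en-1-yl)-2-{[(1R,2S)-2-phenylcyclohexyl]oxy}-3,4-dihydro-2H-chromene-8-carboxylate | COC(=O)c1c(O)c(CC=C(C)C)c(OC)c2c1O[C@H](O[C@@H]3CCCC[C@H]3c3ccccc3)[C@@H](c3ccc(OC(=O)c4ccccc4)c4c3OC(C)(C)C=C4)C2 | intermediate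
20 | methyl (3R)-3-[5-(benzoyloxy)-2,2-dimethyl-2H-chromen-8-yl]-7-hydroxy-5-methoxy-6-(3-methylbut-2-en-1-yl)-3,4-dihydro-2H-chromene-8-carboxylate | COC(=O)c1c(O)c(CC=C(C)C)c(OC)c2c1OC[C@@H](c1ccc(OC(=O)c3ccccc3)c3c1OC(C)(C)C=C3)C2 | intermediate
21 | (3R)-7-hydroxy-3-(5-hydroxy-2,2-dimethyl-2H-chromen-8-yl)-5-methoxy-6-(3-methylbut-2-en-1-yl)-3,4-dihydro-2H-chromene-8-carboxylic acid | OC(=O)c1c(O)c(CC=C(C)C)c(OC)c2c1OC[C@@H](c1ccc(O)c3c1OC(C)(C)C=C3)C2 | intermediate
22 | (3R)-3-(5-hydroxy-2,2-dimethyl-2H-chromen-8-yl)-5-methoxy-6-(3-methylbut-2-en-1-yl)-3,4-dihydro-2H-chromen-7-ol | COc1c(CC=C(C)C)c(O)cc2c1C[C@H](c1ccc(O)c3c1OC(C)(C)C=C3)CO2 | target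

**Totals**
Total step count: 9. Longest linear sequence: 6 steps (1 → 2 → 4 → 11 → 19 → 20 → 22).

**Steps most likely to fail**

Step 7. The risks are slow or unselective cycloaddition and loss of material when the crude salt-containing mixture is heated; the facial sense also rests on a conformational model, and if it proves opposite, the commercial enantiomer of 5 corrects it. The fallback sets out from 15 and 11 and separates the two ring closures. The cycloaddition is stopped at 40 °C and cycloadduct 18 is isolated and freed of its minor diastereomer. Ring D is then closed in a separate flask by a different mechanism, gold-catalysed 6-endo hydroarylation of the aryl propargyl ether (Ph3PAuNTf2, CH2Cl2, 23 °C), and the route is rejoined at 19. This fallback makes no new compound (F0).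

Step 8. Lewis-acid ionisation could instead break the ring C–O bond (giving a ring-opened ether) or erode C3 through the 4H-chromene. The fallback sets out from 19 and abandons direct reduction. Mild acid hydrolysis (PPTS, acetone/H2O) removes the auxiliary to give the lactol methyl (3R)-3-[5-(benzoyloxy)-2,2-dimethyl-2H-chromen-8-yl]-2,7-dihydroxy-5-methoxy-6-(3-methylbut-2-en-1-yl)-3,4-dihydro-2H-chromene-8-carboxylate F1. NaBH4 in EtOH at 0 °C reduces its open form to the diol methyl 3-{(2R)-2-[5-(benzoyloxy)-2,2-dimethyl-2H-chromen-8-yl]-3-hydroxypropyl}-2,6-dihydroxy-4-methoxy-5-(3-methylbut-2-en-1-yl)benzoate F2. Mitsunobu etherification (PPh3, DIAD, THF) between the primary alcohol and the ortho phenol recloses ring C, and the route is rejoined at 20.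

Step 5. Direct C-prenylation may give mainly O-alkylation or bis-prenylation. The fallback sets out from 12 and installs the prenyl group by rearrangement instead. Pd(PPh3)4-catalysed O-alkylation with tert-butyl 2-methylbut-3-en-2-yl carbonate gives the tertiary allyl ether methyl 2-hydroxy-4-methoxy-6-[(2-methylbut-3-en-2-yl)oxy]benzoate F3. Its thermal aromatic Claisen rearrangement (toluene, 110 °C) can only reach the free ortho carbon, and the route is rejoined at 14.

**Further compounds**
F0 | step 7 | none | none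
F1 | step 8 | methyl (3R)-3-[5-(benzoyloxy)-2,2-dimethyl-2H-chromen-8-yl]-2,7-dihydroxy-5-methoxy-6-(3-methylbut-2-en-1-yl)-3,4-dihydro-2H-chromene-8-carboxylate | COC(=O)c1c(O)c(CC=C(C)C)c(OC)c2c1OC(O)[C@@H](c1ccc(OC(=O)c3ccccc3)c3c1OC(C)(C)C=C3)C2
F2 | step 8 | methyl 3-{(2R)-2-[5-(benzoyloxy)-2,2-dimethyl-2H-chromen-8-yl]-3-hydroxypropyl}-2,6-dihydroxy-4-methoxy-5-(3-methylbut-2-en-1-yl)benzoate | COC(=O)c1c(O)c(CC=C(C)C)c(OC)c(C[C@@H](CO)c2ccc(OC(=O)c3ccccc3)c3c2OC(C)(C)C=C3)c1O
F3 | step 5 | methyl 2-hydroxy-4-methoxy-6-[(2-methylbut-3-en-2-yl)oxy]benzoate | COC(=O)c1c(O)cc(OC)cc1OC(C)(C)C=C
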